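**Retrosynthetic overview**

1. Cordycicadin B ⇒ its C2′-epimeric mixture: the furan-bearing carbon is set last, by kinetic protonation of the γ-lactone enolate.
2. Ten-membered lactone ⇒ hydroxy keto acid, cut at the C1(=O)–O–C9 bond; in the forward direction this C–O bond is made through a lactol-derived acyl ketal that is ring-expanded (key step).
3. γ-Lactone ⇒ acyclic 3,4-anti hydroxy diester, cut at the O3–C1′ bond; its C4–C2′ bond ⇒ Mukaiyama–Michael addition of a furylacetate ketene acetal to a γ-silyloxy (E)-enone.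
4. Enone ⇒ (E)-4-oxo-2-enal (oxidative opening of a 2-alkylfuran) plus an asymmetric acetate aldol; furylacetate ⇒ radical C–H carboxymethylation; both halves ⇒ (R)-4-(furan-2-yl)butan-2-ol.
5. Ring order: furan (present from the start), then γ-lactone (step 8), then ten-membered lactone (step 9).

Locants: C1–C10 is the decanolide chain (C1 lactone carbonyl, C3 oxygen-bearing fusion carbon, C4 fusion carbon, C6 ketone, C9 methyl carbinol); C1′–C10′ is the furan chain (C1′ γ-lactone carbonyl, C2′ carbon bearing the furan, C9′ side-chain carbinol). The target is (3S,4S,9R,2′S,9′R), with the furan, C5 and C2 all on the same face of the γ-lactone.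

Assumption: the hand of the disulfonimide catalyst in step 5 is taken as the one that attacks the Si face of the aldehyde; if the sense is the reverse, its antipode is used.

**Step 1**
Reactants: 1 4-(furan-2-yl)butan-2-one
Product: 2 (R)-4-(furan-2-yl)butan-2-ol
Conditions: Lactobacillus brevis alcohol dehydrogenase, NADP+ (cat.), MgCl2 (1 mM), i-PrOH, phosphate buffer pH 7, 30 °C
Reagents that add atoms: none
Why: Biocatalytic ketone reduction by an anti-Prelog alcohol dehydrogenase delivers hydride to the Si face of the methyl ketone, giving the (R)-carbinol that becomes both C9 and C9′.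

**Step 2**
Reactants: 2 (R)-4-(furan-2-yl)butan-2-ol
Product: 3 (R)-tert-butyl{[4-(furan-2-yl)butan-2-yl]oxy}dimethylsilane
Conditions: TBSCl, imidazole, DMF, rt
Reagents that add atoms: tert-butyldimethylsilyl chloride, CC(C)(C)[Si](C)(C)Cl
Why: Standard silyl ether formation keeps the hydroxyl from forming a spiroketal during the furan oxidation and leaves the stereocentre untouched.

**Step 3**
Reactants: 3 (R)-tert-butyl{[4-(furan-2-yl)butan-2-yl]oxy}dimethylsilane
Product: 5 (R,E)-7-[(tert-butyldimethylsilyl)oxy]-4-oxooct-2-enal, via Z-oxoenal 4 (not isolated)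
Conditions: NBS, NaHCO3, acetone/H2O (10:1), −15 °C; then pyridine, rt
Reagents that add atoms: water, O
Why: Achmatowicz-type oxidative ring opening of the 2-alkylfuran gives the (Z)-4-oxo-2-enal, which pyridine isomerises to the (E)-isomer by reversible conjugate addition.

**Step 4**
Reactants: 6 tert-butyl acetate
Product: 8 tert-butyl{[1-(tert-butoxy)ethenyl]oxy}dimethylsilane, via lithium enolate 7 (not isolated)
Conditions: LiN(i-Pr)2, THF, −78 °C; then TBSCl, DMPU, −78 °C to rt
Reagents that add atoms: tert-butyldimethylsilyl chloride, CC(C)(C)[Si](C)(C)Cl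
Why: O-Silylation of the ester enolate gives the ketene silyl acetal needed for the Mukaiyama aldol.

**Step 5**
Reactants: 5 (R,E)-7-[(tert-butyldimethylsilyl)oxy]-4-oxooct-2-enal; 8 tert-butyl{[1-(tert-butoxy)ethenyl]oxy}dimethylsilane
Product: 9 tert-butyl (3S,4E,9R)-3,9-bis[(tert-butyldimethylsilyl)oxy]-6-oxodec-4-enoate
Conditions: (S)-3,3′-bis[3,5-bis(trifluoromethyl)phenyl]-1,1′-binaphthyl-2,2′-disulfonimide (5 mol %), Et2O, −78 °C
Reagents that add atoms: none
Why: Disulfonimide-catalysed asymmetric Mukaiyama aldol, in which the ketene acetal adds to the Si face of the aldehyde (faster than to the ketone or the enone) and silyl transfer delivers the (3S) silyl ether directly.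

**Step 6**
Reactants: 2 (R)-4-(furan-2-yl)butan-2-ol
Product: 10 ethyl 2-{5-[(R)-3-hydroxybutyl]furan-2-yl}acetate
Conditions: ICH2CO2Et (3 equiv), FeSO4·7H2O (0.5 equiv), 30% H2O2, DMSO, rt
Reagents that add atoms: ethyl iodoacetate, CCOC(=O)CI
Why: Homolytic aromatic substitution (Minisci-type), in which the electrophilic ethoxycarbonylmethyl radical adds to the only free α-position of the furan and the adduct is re-aromatised by oxidation, with the free alcohol tolerated.

**Step 7**
Reactants: 10 ethyl 2-{5-[(R)-3-hydroxybutyl]furan-2-yl}acetate; 9 tert-butyl (3S,4E,9R)-3,9-bis[(tert-butyldimethylsilyl)oxy]-6-oxodec-4-enoate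
Product: 13 tert-butyl (3S,4S,9R)-3,9-bis[(tert-butyldimethylsilyl)oxy]-4-{2-ethoxy-1-[5-((R)-3-hydroxybutyl)furan-2-yl]-2-oxoethyl}-6-oxodecanoate (C2′ epimers), via ketene silyl acetal 11 (not isolated), via silyl enol ether adduct 12 (not isolated)
Conditions: LiN(i-Pr)2 (2.2 equiv), TMSCl (2.6 equiv, in situ quench), THF, −78 °C; pentane, filter, concentrate; then 9, HNTf2 (2 mol %), CH2Cl2, −78 °C; 1 M HCl, THF, 0 °C
Reagents that add atoms: none
Why: Mukaiyama–Michael addition through an open transition state, where the C3 silyloxy group lies anti to the incoming nucleophile and C3–H eclipses the alkene (modified Felkin–Anh, minimal A(1,3) strain), giving the 3,4-anti adduct with (4S) while C2′ forms as a mixture that is corrected in step 10.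

**Step 8**
Reactants: 13 tert-butyl (3S,4S,9R)-3,9-bis[(tert-butyldimethylsilyl)oxy]-4-{2-ethoxy-1-[5-((R)-3-hydroxybutyl)furan-2-yl]-2-oxoethyl}-6-oxodecanoate
Product: 15 2-{(2S,3S)-4-[5-((R)-3-hydroxybutyl)furan-2-yl]-3-[(R)-5-hydroxy-2-oxohexyl]-5-oxotetrahydrofuran-2-yl}acetic acid (C2′ epimers), via hydroxy ester acid 14 (not isolated)
Conditions: TFA/CH2Cl2/H2O (10:10:1), 0 °C to rt; then aq. NaHCO3/MeOH, 0 °C; acidify to pH 3
Reagents that add atoms: none
Why: Acidolysis removes the tert-butyl ester and both silyl ethers, and the freed C3 hydroxyl closes the γ-lactone on the ethyl ester (5-exo-trig transesterification with retention at C3), which drains any reversibly formed spiroketal and turns the 3,4-anti relationship into the cis arrangement of C2 and C5 on the lactone.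

**Step 9**
Reactants: 15 2-{(2S,3S)-4-[5-((R)-3-hydroxybutyl)furan-2-yl]-3-[(R)-5-hydroxy-2-oxohexyl]-5-oxotetrahydrofuran-2-yl}acetic acid
Product: 17 ten-membered keto lactone (3S,4S,9R,9′R; C2′ epimers), via spiro acyl ketal 16 (not isolated)
Conditions: PPTS (10 mol %), 4 Å MS, PhMe (2 mM), 40 °C; then DMAP (1.2 equiv), 80 °C
Reagents that add atoms: none
Why: Proposed new method: the γ-hydroxy ketone of 15 ionises under mild acid to its cyclic oxocarbenium ion, which the C1 carboxylic acid traps to give the seven-membered acyl ketal 16 (the way a carboxylic acid adds to dihydropyran to give a THP ester), and DMAP then attacks this activated ester so that the expelled hemiketal alkoxide collapses to the C6 ketone and frees the C9 alkoxide beside the acylpyridinium, which closes the ten-membered lactone irreversibly while the remote C9′ hydroxyl never enters the relay; the closest known reactions are THP-ester formation, DMAP acyl transfer as in Steglich and Shiina lactonisations, and ring expansion of lactones by side-chain acyl transfer.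

**Step 10**
Reactants: 17 ten-membered keto lactone (3S,4S,9R,9′R; C2′ epimers)
Product: 19 cordycicadin B, via dilithium enolate 18 (not isolated)
Conditions: LiN(SiMe3)2 (2.1 equiv), THF, −78 °C, 10 min; then AcOH, THF, −78 °C
Reagents that add atoms: none
Why: Kinetic protonation of the α-furyl lactone enolate (the most acidic C–H) occurs from the face opposite C5 and the ten-membered ring, which places the furan cis to C5 and sets (2′S).

**Compound list**

1 | 4-(furan-2-yl)butan-2-one | CC(=O)CCc1ccco1 | starting material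
2 | (R)-4-(furan-2-yl)butan-2-ol | C[C@@H](O)CCc1ccco1 | intermediate
3 | (R)-tert-butyl{[4-(furan-2-yl)butan-2-yl]oxy}dimethylsilane | C[C@@H](O[Si](C)(C)C(C)(C)C)CCc1ccco1 | intermediate
4 | (R,Z)-7-[(tert-butyldimethylsilyl)oxy]-4-oxooct-2-enal | C[C@@H](O[Si](C)(C)C(C)(C)C)CCC(=O)/C=C\C=O | intermediate (not isolated)
5 | (R,E)-7-[(tert-butyldimethylsilyl)oxy]-4-oxooct-2-enal | C[C@@H](O[Si](C)(C)C(C)(C)C)CCC(=O)/C=C/C=O | intermediate
6 | tert-butyl acetate | CC(=O)OC(C)(C)C | starting material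
7 | lithium 1-(tert-butoxy)ethen-1-olate | [Li+].C=C([O-])OC(C)(C)C | intermediate (not isolated)
8 | tert-butyl{[1-(tert-butoxy)ethenyl]oxy}dimethylsilane | C=C(OC(C)(C)C)O[Si](C)(C)C(C)(C)C | intermediate
9 | tert-butyl (3S,4E,9R)-3,9-bis[(tert-butyldimethylsilyl)oxy]-6-oxodec-4-enoate | CC(C)(C)OC(=O)C[C@H](O[Si](C)(C)C(C)(C)C)/C=C/C(=O)CC[C@@H](C)O[Si](C)(C)C(C)(C)C | intermediate
10 | ethyl 2-{5-[(R)-3-hydroxybutyl]furan-2-yl}acetate | CCOC(=O)Cc1ccc(CC[C@@H](C)O)o1 | intermediate
11 | {[1-ethoxy-2-(5-{(R)-3-[(trimethylsilyl)oxy]butyl}furan-2-yl)ethenyl]oxy}trimethylsilane (E/Z mixture) | CCOC(O[Si](C)(C)C)=Cc1ccc(CC[C@@H](C)O[Si](C)(C)C)o1 | intermediate (not isolated)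
12 | tert-butyl (3S,4S,9R)-3,9-bis[(tert-butyldimethylsilyl)oxy]-4-[2-ethoxy-2-oxo-1-(5-{(R)-3-[(trimethylsilyl)oxy]butyl}furan-2-yl)ethyl]-6-[(trimethylsilyl)oxy]dec-5-enoate (C2′ epimers) | CC(C)(C)OC(=O)C[C@H](O[Si](C)(C)C(C)(C)C)[C@@H](C=C(O[Si](C)(C)C)CC[C@@H](C)O[Si](C)(C)C(C)(C)C)C(C(=O)OCC)c1ccc(CC[C@@H](C)O[Si](C)(C)C)o1 | intermediate (not isolated)
13 | tert-butyl (3S,4S,9R)-3,9-bis[(tert-butyldimethylsilyl)oxy]-4-{2-ethoxy-1-[5-((R)-3-hydroxybutyl)furan-2-yl]-2-oxoethyl}-6-oxodecanoate (C2′ epimers) | CC(C)(C)OC(=O)C[C@H](O[Si](C)(C)C(C)(C)C)[C@@H](CC(=O)CC[C@@H](C)O[Si](C)(C)C(C)(C)C)C(C(=O)OCC)c1ccc(CC[C@@H](C)O)o1 | intermediate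
14 | (3S,4S,9R)-4-{2-ethoxy-1-[5-((R)-3-hydroxybutyl)furan-2-yl]-2-oxoethyl}-3,9-dihydroxy-6-oxodecanoic acid (C2′ epimers) | OC(=O)C[C@H](O)[C@@H](CC(=O)CC[C@@H](C)O)C(C(=O)OCC)c1ccc(CC[C@@H](C)O)o1 | intermediate (not isolated)
15 | 2-{(2S,3S)-4-[5-((R)-3-hydroxybutyl)furan-2-yl]-3-[(R)-5-hydroxy-2-oxohexyl]-5-oxotetrahydrofuran-2-yl}acetic acid (C2′ epimers) | C[C@@H](O)CCC(=O)C[C@@H]2[C@H](CC(=O)O)OC(=O)C2c1ccc(CC[C@@H](C)O)o1 | intermediate
16 | spiro acyl ketal of 15: C6 is a ketal carbon bonded to the C9 oxygen (five-membered ring) and to the C1 acyloxy oxygen (seven-membered ring), γ-lactone retained (3S,4S,9R,9′R; C6 and C2′ mixtures) | C[C@@H]1CCC3(O1)C[C@@H]2[C@H](CC(=O)O3)OC(=O)C2c1ccc(CC[C@@H](C)O)o1 | intermediate (not isolated)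
17 | ten-membered keto lactone cis-fused to the γ-lactone, (3S,4S,9R,9′R), C2′ epimers (cordycicadin B and its 2′-epimer) | C[C@@H]1CCC(=O)C[C@@H]2[C@H](CC(=O)O1)OC(=O)C2c1ccc(CC[C@@H](C)O)o1 | intermediate
18 | dilithium salt of 17: γ-lactone enolate and C9′ alkoxide | [Li+].[Li+].C[C@@H]1CCC(=O)C[C@@H]2[C@H](CC(=O)O1)OC([O-])=C2c1ccc(CC[C@@H](C)[O-])o1 | intermediate (not isolated)
19 | cordycicadin B, (3S,4S,9R,2′S,9′R): 6-oxodecan-9-olide cis-fused at C3/C4 to a γ-butyrolactone whose C2′ carries a 5-[(R)-3-hydroxybutyl]furan-2-yl group cis to C5 | C[C@@H]1CCC(=O)C[C@@H]2[C@H](CC(=O)O1)OC(=O)[C@@H]2c1ccc(CC[C@@H](C)O)o1 | target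

**Step count**

Total: 10 steps. Longest linear sequence: 8 steps (steps 1, 2, 3, 5, 7, 8, 9, 10).

**Three steps most likely to fail**

Step 9 (the new acyl-ketal relay lactonisation). The acyl ketal may not form cleanly, or DMAP may not open it. The fallback uses known chemistry, sets out from 10 and comes back at 17. The side-chain alcohol of 10 is protected (TBDPSCl, imidazole, DMF) as ethyl 2-{5-[(R)-3-((tert-butyldiphenylsilyl)oxy)butyl]furan-2-yl}acetate F5. F5 is carried through the Mukaiyama–Michael addition with 9 (conditions of step 7) to the silyl-protected adduct F6 and through the trifluoroacetic acid unmasking (conditions of step 8, which the TBDPS ether survives) to the seco acid F7. A Shiina macrolactonisation (2-methyl-6-nitrobenzoic anhydride, DMAP, Et3N, PhMe, 1 mM, slow addition), now with only the C9 hydroxyl free, gives the protected ten-membered lactone F8. HF·pyridine in THF removes the TBDPS group and returns 17.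

Step 7 (facial selectivity of the addition to the acyclic enone, and acid sensitivity of the partners). The fallback replaces open-chain control by ring control, sets out from 9 and comes back at 17. The less hindered C9 silyl ether of 9 is removed (HF·pyridine/pyridine, THF, 0 °C) to give tert-butyl (3S,4E,9R)-3-[(tert-butyldimethylsilyl)oxy]-9-hydroxy-6-oxodec-4-enoate F1. The tert-butyl ester is cleaved without loss of the C3 silyl ether (TMSOTf, 2,6-lutidine, CH2Cl2; aqueous work-up) to the acid F2. Shiina macrolactonisation closes the ten-membered (E)-enone lactone (4S,5E,10R)-4-[(tert-butyldimethylsilyl)oxy]-10-methyloxacyclodec-5-ene-2,7-dione F3. Ketene silyl acetal 11 is then added to the ring enone (HNTf2 cat., CH2Cl2, −78 °C), where only the outer face of the alkene is open, to give the ring adduct F4. HF·pyridine removes the C3 silyl group and the freed hydroxyl lactonises onto the ethyl ester to give 17.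

Step 10 (enolate chemistry next to a ketone and a β-acyloxy ester: Dieckmann closure, retro-Michael or elimination could compete, and the face selectivity rests on the substrate alone). The fallback moves the control to a reagent, sets out from 17 and comes back at 19. Compound 17 is converted (LiN(SiMe3)2, TMSCl, THF, −78 °C) into the isolated bis-silyl derivative, the γ-lactone ketene silyl acetal with a C9′ trimethylsilyl ether, F9. F9 is protonated at −78 °C in toluene with the Lewis-acid-assisted chiral Brønsted acid (R)-BINOL·SnCl4 (hand chosen to match protonation from the face opposite C5). Aqueous work-up removes the silyl ether and gives 19.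

**Further compounds**

F1 | step 7 | tert-butyl (3S,4E,9R)-3-[(tert-butyldimethylsilyl)oxy]-9-hydroxy-6-oxodec-4-enoate | CC(C)(C)OC(=O)C[C@H](O[Si](C)(C)C(C)(C)C)/C=C/C(=O)CC[C@@H](C)O
F2 | step 7 | (3S,4E,9R)-3-[(tert-butyldimethylsilyl)oxy]-9-hydroxy-6-oxodec-4-enoic acid | OC(=O)C[C@H](O[Si](C)(C)C(C)(C)C)/C=C/C(=O)CC[C@@H](C)O
F3 | step 7 | (4S,5E,10R)-4-[(tert-butyldimethylsilyl)oxy]-10-methyloxacyclodec-5-ene-2,7-dione | C[C@@H]1CCC(=O)/C=C/[C@@H](O[Si](C)(C)C(C)(C)C)CC(=O)O1
F4 | step 7 | ethyl 2-{(4S,5S,10R)-4-[(tert-butyldimethylsilyl)oxy]-10-methyl-2,7-dioxooxecan-5-yl}-2-{5-[(R)-3-hydroxybutyl]furan-2-yl}acetate (C2′ epimers) | C[C@@H]1CCC(=O)C[C@@H](C(C(=O)OCC)c2ccc(CC[C@@H](C)O)o2)[C@@H](O[Si](C)(C)C(C)(C)C)CC(=O)O1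
F5 | step 9 | ethyl 2-{5-[(R)-3-((tert-butyldiphenylsilyl)oxy)butyl]furan-2-yl}acetate | CCOC(=O)Cc1ccc(CC[C@@H](C)O[Si](c2ccccc2)(c2ccccc2)C(C)(C)C)o1
F6 | step 9 | tert-butyl (3S,4S,9R)-3,9-bis[(tert-butyldimethylsilyl)oxy]-4-{1-[5-((R)-3-((tert-butyldiphenylsilyl)oxy)butyl)furan-2-yl]-2-ethoxy-2-oxoethyl}-6-oxodecanoate (C2′ epimers) | CC(C)(C)OC(=O)C[C@H](O[Si](C)(C)C(C)(C)C)[C@@H](CC(=O)CC[C@@H](C)O[Si](C)(C)C(C)(C)C)C(C(=O)OCC)c1ccc(CC[C@@H](C)O[Si](c2ccccc2)(c2ccccc2)C(C)(C)C)o1
F7 | step 9 | 2-{(2S,3S)-4-[5-((R)-3-((tert-butyldiphenylsilyl)oxy)butyl)furan-2-yl]-3-[(R)-5-hydroxy-2-oxohexyl]-5-oxotetrahydrofuran-2-yl}acetic acid (C2′ epimers) | C[C@@H](O)CCC(=O)C[C@@H]2[C@H](CC(=O)O)OC(=O)C2c1ccc(CC[C@@H](C)O[Si](c3ccccc3)(c3ccccc3)C(C)(C)C)o1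
F8 | step 9 | C9′ tert-butyldiphenylsilyl ether of 17 (C2′ epimers) | C[C@@H]1CCC(=O)C[C@@H]2[C@H](CC(=O)O1)OC(=O)C2c1ccc(CC[C@@H](C)O[Si](c3ccccc3)(c3ccccc3)C(C)(C)C)o1
F9 | step 10 | γ-lactone trimethylsilyl ketene acetal of 17 with a C9′ trimethylsilyl ether | C[C@@H]1CCC(=O)C[C@@H]2[C@H](CC(=O)O1)OC(O[Si](C)(C)C)=C2c1ccc(CC[C@@H](C)O[Si](C)(C)C)o1
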